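## Retrosynthetic overview

1. Target 22 ⇒ diacid 21, by site-selective esterification of the unhindered C15 acid.
2. 21 ⇒ C14 alkene acid 15 + ethylene 16 + (R)-β-butyrolactone 17. C12–C13 comes from SN2 opening of the strained four-membered lactone by a C12 magnesium/copper reagent. That reagent is made in the same flask by a magnesium-ene addition to ethylene, which forms C9–C11.
3. Enabling feature: C17=C8–C9–C11–C12 is a 4-pentenyl unit. The exocyclic methylene on ring B is allylic to C9 and C12 lies two carbons further out, which is the pattern left by a C17–C8–C9 allyl metal adding to C2H4. C13 is β to the C15 carbonyl, which is the pattern left by alkyl–O opening of a β-lactone.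
4. 15 ⇒ enone 11 (cis-selective cuprate methylation at C10, enol triflate, Negishi methylation) ⇒ keto-lactone 9, whose temporary C19–O–C10 ring fixes C5.
5. Ring order: ring A is present in 1, with C4 set by asymmetric conjugate addition. Ring B is closed by Robinson annulation (steps 2–3). The temporary lactone ring is closed in step 4 and opened in step 5.

Key step: step 8

Remark: labdane numbering is used. The given SMILES encodes a cis-fused decalin, (4S,5R,9R,10S,13R). H-5, C-20, C-11 and the C-4 methyl lie on one face (α in the usual drawing); the C-4 carboxyl and H-9 lie on the other (β). The route is planned for exactly this isomer.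

## Route

Step 1
Reactants: 1 methyl 3-oxocyclohex-1-ene-1-carboxylate
Product: 3 methyl (S)-1-methyl-3-(trimethylsilyloxy)cyclohex-2-ene-1-carboxylate, via zinc enolate 2 (not isolated)
Conditions: Me2Zn (3 equiv), (CuOTf)2·C6H6 (2.5 mol %), chiral bidentate NHC–Ag complex (2.5 mol %), t-BuOMe, −30 °C; then TMSOTf, Et3N, −78 → 0 °C
Reagents that add atoms: dimethylzinc, C[Zn]C; trimethylsilyl trifluoromethanesulfonate, C[Si](C)(C)OS(=O)(=O)C(F)(F)F
Why: Copper/chiral-NHC-catalysed asymmetric conjugate addition of a dialkylzinc to a β-ester-substituted cyclic enone is an established route to all-carbon quaternary centres; the ligand enantiomer is chosen so that methyl adds to the face giving (S)-C4, and O-silylation of 2 fixes the enolate regiochemistry at C5/C10.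

Step 2
Reactants: 3 silyl enol ether; 4 but-3-en-2-one
Product: 6 methyl (1S)-1-methyl-3-oxo-2-(3-oxobutyl)cyclohexane-1-carboxylate (C5 epimers), via silyl enol ether 5 (not isolated)
Conditions: 4 (1.5 equiv), HNTf2 (2 mol %), CH2Cl2, −78 °C; then 1 M HCl, THF, 0 °C
Reagents that add atoms: none
Why: In this Mukaiyama–Michael addition the regiodefined silyl enol ether attacks the silylium-activated enone terminus and forms C5–C6 at the hindered α-carbon that the free ketone would not enolise towards, while the C5 configuration is not yet relevant because it stays epimerisable.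

Step 3
Reactants: 6 diketone
Product: 7 methyl (1S)-1-methyl-6-oxo-1,2,3,4,6,7,8,8a-octahydronaphthalene-1-carboxylate (C5 epimers)
Conditions: pyrrolidine (30 mol %), AcOH (30 mol %), toluene, reflux, Dean–Stark
Reagents that add atoms: none
Why: The intramolecular aldol condensation (second half of a Robinson annulation) closes ring B by attack of C9 on the C10 carbonyl under enamine/acid catalysis, which avoids the alkoxide conditions under which a Claisen-type attack on the ester could compete, and C5 remains a mixture.

Step 4
Reactants: 7 enone methyl ester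
Product: 9 tricyclic keto γ-lactone (8-oxo, C19–O–C10 bridge on the β face, H-5α, trans-fused decalin), via enone acids 8 (not isolated)
Conditions: LiI, 2,6-lutidine, reflux; 1 M HCl work-up; then TsOH·H2O (10 mol %), toluene, 80 °C
Reagents that add atoms: none
Why: SN2 dealkylation of the hindered methyl ester by iodide frees the acid, and acid-catalysed equilibration (the C5 epimers interconvert through the Δ5(10) dienol) should drain the mixture into the intramolecular oxa-Michael adduct, because only the epimer with H-5 anti to the carboxyl can close a chair–chair trans-fused γ-lactone, which sets C5.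

Step 5
Reactants: 9 keto-lactone
Product: 11 triisopropylsilyl (1S,8aR)-1-methyl-6-oxo-1,2,3,4,6,7,8,8a-octahydronaphthalene-1-carboxylate, via enone carboxylate salt 10 (not isolated)
Conditions: DBU, CH2Cl2, 0 °C; then TIPSCl, 0 °C → rt
Reagents that add atoms: triisopropylsilyl chloride, CC(C)[Si](Cl)(C(C)C)C(C)C
Why: E1cB opening of the β-acyloxy ketone (axial C10–O antiperiplanar to H-9α) regenerates the enone without touching C5, and silylation of the carboxylate gives a bulky axial ester that shields the β face of C10 for the next step.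

Step 6
Reactants: 11 enone silyl ester
Product: 13 cis-fused enol triflate (C8–OTf, C8=C9, 10α-methyl, H-5α, 4β-CO2TIPS), via lithium enolate 12 (not isolated)
Conditions: Me2CuLi (from MeLi and CuI), Et2O, −78 → −30 °C; then PhNTf2, THF, −78 → 0 °C
Reagents that add atoms: lithium dimethylcuprate, [Li+].C[Cu-]C; N-phenylbis(trifluoromethanesulfonimide), O=S(=O)(N(c1ccccc1)S(=O)(=O)C(F)(F)F)C(F)(F)F
Why: Cuprate 1,4-addition to Δ1(9)-2-octalone-type enones is the standard entry to cis-fused angular-methyl decalones, the axial silyl ester on the β face reinforces attack on C10 from the α face (methyl cis to H-5), and the regiodefined enolate 12 is trapped on oxygen by PhNTf2.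

Step 7
Reactants: 13 enol triflate
Product: 15 (1S,4aS,8aR)-1,4a,6-trimethyl-1,2,3,4,4a,7,8,8a-octahydronaphthalene-1-carboxylic acid, via alkene silyl ester 14 (not isolated)
Conditions: Me2Zn, Pd(dppf)Cl2 (5 mol %), THF, 50 °C; work-up; then TBAF, THF, 0 °C; 1 M HCl
Reagents that add atoms: dimethylzinc, C[Zn]C
Why: Negishi cross-coupling of the alkenyl triflate installs C17 with the double bond held at C8=C9, and fluoride cleaves the silyl ester under conditions that leave the trisubstituted alkene in place.

Step 8
Reactants: 15 alkene acid; 16 ethylene; 17 (R)-β-butyrolactone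
Product: 21 (1S,4aS,5R,8aR)-5-[(3R)-4-carboxy-3-methylbutyl]-1,4a-dimethyl-6-methylidenedecahydronaphthalene-1-carboxylic acid, via allylpotassium 18 (not isolated), via allylmagnesium bromide 19 (not isolated), via pentenylmagnesium bromide 20 (not isolated)
Conditions: n-BuLi/KOt-Bu (2.3 equiv each), THF, −78 → −45 °C; MgBr2·OEt2, → 0 °C; 16 (40 bar), 60 °C, autoclave; vent; CuBr·SMe2 (15 mol %), Me2S, 17, −40 → 0 °C; 1 M HCl
Reagents that add atoms: none
Why: Proposed new method: superbase metalation of the carboxylate of 15 at the C17 methyl group gives the C17–C8–C9 allyl anion 18, which after exchange to magnesium (19) adds to ethylene through a six-centre suprafacial magnesium-ene transition state, so that C9–C11 forms, the double bond moves to C8=C17 and magnesium ends on C12 (20); Cu(I) then lets 20 open lactone 17 by SN2 attack at its O-bearing carbon, the release of four-ring strain driving formation of C12–C13. The closest known reaction types are the intermolecular magnesium-ene addition of 2-alkenylmagnesium halides to ethylene and the copper-catalysed alkyl–oxygen opening of β-methyl-β-propiolactone by primary Grignard reagents to 3-methylalkanoic acids; what is new is their telescoping on a hindered ring allyl system that carries a carboxylate. No ring is closed and one four-membered ring is opened. C9 is controlled by the cis-decalin: in the half-chair with C1 pseudoaxial on the concave β face, ethylene can reach C9 only antiperiplanar to C1–C10 from the convex α face, which places C11 cis to C20, and C13 is set by inversion at the stereocentre of (R)-17. The step needs methyl over ring-CH2 (C7) metalation, γ (C9) over α (C17) attack, a single ethylene insertion and alkyl–O over acyl–O cleavage; these are secured respectively by the known methyl preference of 1-methylcycloalkenes, by the cyclic ene transition state with magnesium on the primary carbon, by the inertness of the alkyl Grignard 20 towards ethylene, and by the soft copper reagent. The C19 carboxylate needs no protecting group because it is inert to every organometallic present.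

Step 9
Reactants: 21 diacid
Product: 22 (1S,4aS,5R,8aR)-5-[(3R)-5-methoxy-3-methyl-5-oxopentyl]-1,4a-dimethyl-6-methylidenedecahydronaphthalene-1-carboxylic acid (target)
Conditions: MeOH (3 equiv), EDC·HCl (1.05 equiv), DMAP (10 mol %), CH2Cl2, 0 °C
Reagents that add atoms: methanol, CO
Why: Steglich-type carbodiimide/DMAP esterification is governed by steric access, so the chain C15 acid should be activated and methanolysed while the tertiary C19 acid stays free, and no stereocentre is touched.

## Compound list

1 | methyl 3-oxocyclohex-1-ene-1-carboxylate | COC(=O)C1=CC(=O)CCC1 | starting material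
2 | methylzinc enolate of methyl (S)-1-methyl-3-oxocyclohexane-1-carboxylate | C[Zn]OC1=C[C@@](C)(C(=O)OC)CCC1 | intermediate
3 | methyl (S)-1-methyl-3-(trimethylsilyloxy)cyclohex-2-ene-1-carboxylate | C[Si](C)(C)OC1=C[C@@](C)(C(=O)OC)CCC1 | intermediate
4 | but-3-en-2-one (methyl vinyl ketone) | C=CC(C)=O | starting material
5 | trimethylsilyl enol ether of diketone 6 (C8–OTMS, C7=C8; C5 epimers) | CC(O[Si](C)(C)C)=CCC1C(=O)CCC[C@]1(C)C(=O)OC | intermediate
6 | methyl (1S)-1-methyl-3-oxo-2-(3-oxobutyl)cyclohexane-1-carboxylate (C5 epimers) | CC(=O)CCC1C(=O)CCC[C@]1(C)C(=O)OC | intermediate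
7 | methyl (1S)-1-methyl-6-oxo-1,2,3,4,6,7,8,8a-octahydronaphthalene-1-carboxylate (C5 epimers) | O=C1CCC2C(CCC[C@]2(C)C(=O)OC)=C1 | intermediate
8 | (1S)-1-methyl-6-oxo-1,2,3,4,6,7,8,8a-octahydronaphthalene-1-carboxylic acid (C5 epimers) | O=C1CCC2C(CCC[C@]2(C)C(=O)O)=C1 | intermediate
9 | tricyclic keto γ-lactone (8-oxo, 19,10β-olide, H-5α) | O=C1CC[C@@H]2[C@]3(CCC[C@]2(C)C(=O)O3)C1 | intermediate
10 | DBU-H+ salt of the (4S,5R)-enone carboxylate | O=C1CC[C@@H]2C(CCC[C@]2(C)C(=O)[O-])=C1.C1CCC2=[NH+]CCCN2CC1 | intermediate
11 | triisopropylsilyl (1S,8aR)-1-methyl-6-oxo-1,2,3,4,6,7,8,8a-octahydronaphthalene-1-carboxylate | O=C1CC[C@@H]2C(CCC[C@]2(C)C(=O)O[Si](C(C)C)(C(C)C)C(C)C)=C1 | intermediate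
12 | lithium C8=C9 enolate of the cis-fused 10α-methyl ketone | [Li]OC=1CC[C@@H]2[C@@](C)(CCC[C@]2(C)C(=O)O[Si](C(C)C)(C(C)C)C(C)C)C=1 | intermediate
13 | cis-fused C8 enol triflate, TIPS ester | O=S(=O)(OC=1CC[C@@H]2[C@@](C)(CCC[C@]2(C)C(=O)O[Si](C(C)C)(C(C)C)C(C)C)C=1)C(F)(F)F | intermediate
14 | cis-fused 8-methyl-Δ8(9)-alkene, TIPS ester | CC=1CC[C@@H]2[C@@](C)(CCC[C@]2(C)C(=O)O[Si](C(C)C)(C(C)C)C(C)C)C=1 | intermediate
15 | (1S,4aS,8aR)-1,4a,6-trimethyl-1,2,3,4,4a,7,8,8a-octahydronaphthalene-1-carboxylic acid | CC=1CC[C@@H]2[C@@](C)(CCC[C@]2(C)C(=O)O)C=1 | intermediate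
16 | ethylene | C=C | starting material
17 | (R)-β-butyrolactone, (R)-4-methyloxetan-2-one | C[C@@H]1CC(=O)O1 | starting material
18 | dipotassium salt: C17–C8–C9 allyl anion and C19 carboxylate | [K+].[K+].[CH2-]C=1CC[C@@H]2[C@@](C)(CCC[C@]2(C)C(=O)[O-])C=1 | intermediate
19 | C17 allylmagnesium bromide, C19 bromomagnesium carboxylate | Br[Mg]CC=1CC[C@@H]2[C@@](C)(CCC[C@]2(C)C(=O)O[Mg]Br)C=1 | intermediate
20 | C12 primary alkylmagnesium bromide with C8=C17 methylene, C19 bromomagnesium carboxylate | C=C1CC[C@@H]2[C@@](C)(CCC[C@]2(C)C(=O)O[Mg]Br)[C@@H]1CC[Mg]Br | intermediate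
21 | (4S,5R,9R,10S,13R)-labd-8(17)-ene-15,19-dioic acid, cis-A/B | C=C1CC[C@@H]2[C@@](C)(CCC[C@]2(C)C(=O)O)[C@@H]1CC[C@@H](C)CC(=O)O | intermediate
22 | 15-methyl ester of 21 (CNP0260608.1) | C=C1CC[C@@H]2[C@@](C)(CCC[C@]2(C)C(=O)O)[C@@H]1CC[C@@H](C)CC(=O)OC | target

## Step count and risks

Total steps: 9. Longest linear sequence: 9.

**Step 8 (Proposed new method).**
- What may go wrong:
  - The poorly soluble carboxylate may be metalated slowly or unselectively.
  - The ene addition may be slow at C9, which is flanked by the quaternary C10, so that attack through C17 competes.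
  - The allyl metal may be protonated on heating.
- Fallback (known chemistry): it sets out from 13 and comes back at 21.
  - Kumada coupling of 13 with (trimethylsilyl)methylmagnesium chloride under Pd(0) should give the allylsilane F1.
  - TiCl4-promoted SE2′ opening of ethylene oxide (Hosomi–Sakurai type) from the convex α face should give the C12 primary alcohol F2, with the C8=C17 methylene already in place.
  - Appel iodination gives the primary iodide F3.
  - Iodine–lithium exchange (t-BuLi, −100 °C), transmetalation to magnesium and the known copper-catalysed opening of 17 give the 15-acid 19-silyl ester F4.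
  - TBAF then returns 21.

**Step 4.**
- What may go wrong: equilibration at C5 may be incomplete, or the enone-acid/lactone equilibrium may be unfavourable, so that the stereochemical funnel does not operate.
- Fallback: it sets out from 8 and comes back at 11.
  - The crude acids are silylated directly (TIPSCl, imidazole).
  - 11 is separated by chromatography from the 5-epimeric silyl ester F5.
  - F5 is re-equilibrated through its dienolate with DBU in warm toluene and recycled.

**Step 6.**
- What may go wrong: facial selectivity at C10 may erode, giving trans-fused material, or the silyl ester may be attacked.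
- Fallback: it sets out from 11 and comes back at 13.
  - Luche reduction should give the pseudoequatorial 8α-allylic alcohol F6.
  - Hydroxyl-directed Simmons–Smith cyclopropanation (Et2Zn, CH2I2) delivers the methylene to the α face and gives the cyclopropyl carbinol F7.
  - Dess–Martin oxidation gives the cyclopropyl ketone F8.
  - Reductive cleavage of the C9–CH2 bond, which overlaps with the carbonyl π system (SmI2, HMPA, t-BuOH), gives the angular α-methyl group and enolate 12.
  - Enolate 12 is trapped with PhNTf2 to give 13.

## Further compounds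

F1 | step 8 | C8-(trimethylsilylmethyl) Δ8(9)-allylsilane, TIPS ester | C[Si](C)(C)CC=1CC[C@@H]2[C@@](C)(CCC[C@]2(C)C(=O)O[Si](C(C)C)(C(C)C)C(C)C)C=1
F2 | step 8 | 9α-(2-hydroxyethyl)-8-methylidene cis-decalin, TIPS ester | C=C1CC[C@@H]2[C@@](C)(CCC[C@]2(C)C(=O)O[Si](C(C)C)(C(C)C)C(C)C)[C@@H]1CCO
F3 | step 8 | 9α-(2-iodoethyl)-8-methylidene cis-decalin, TIPS ester | C=C1CC[C@@H]2[C@@](C)(CCC[C@]2(C)C(=O)O[Si](C(C)C)(C(C)C)C(C)C)[C@@H]1CCI
F4 | step 8 | 19-TIPS ester of diacid 21 (free C15 acid) | C=C1CC[C@@H]2[C@@](C)(CCC[C@]2(C)C(=O)O[Si](C(C)C)(C(C)C)C(C)C)[C@@H]1CC[C@@H](C)CC(=O)O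
F5 | step 4 | 5-epimer of enone silyl ester 11 | O=C1CC[C@H]2C(CCC[C@]2(C)C(=O)O[Si](C(C)C)(C(C)C)C(C)C)=C1
F6 | step 6 | 8α-hydroxy-Δ9(10)-allylic alcohol, TIPS ester | O[C@@H]1CC[C@@H]2C(CCC[C@]2(C)C(=O)O[Si](C(C)C)(C(C)C)C(C)C)=C1
F7 | step 6 | 8α-hydroxy-9,10α-methano compound, TIPS ester | O[C@@H]1CC[C@@H]2[C@]3(CCC[C@]2(C)C(=O)O[Si](C(C)C)(C(C)C)C(C)C)C[C@@H]31
F8 | step 6 | 8-oxo-9,10α-methano compound (cyclopropyl ketone), TIPS ester | O=C1CC[C@@H]2[C@]3(CCC[C@]2(C)C(=O)O[Si](C(C)C)(C(C)C)C(C)C)C[C@@H]31
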